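The readings stem from a simulated flask with made-up constants; noise was put on by code.

- A small charge of G, 0.28 mM, carries J to X, and at a given [Q] you can treat J as pseudo-first-order. In the north-east run X and J together stay near half of the charge, and at 8.00 min the north run holds J at 28.2% and the east run at 29.1%, though the east run started with more J.

all flasks: G 0.28 mM

| run | J | L | Q | remark | time |
|---|---|---|---|---|---|
| north-east | 0.11 M | 0.11 M | 0.121 M | run made earlier |  |
| north | 0.055 M | 0.055 M | 0.121 M | run made earlier |  |
| east | 0.083 M | 0.083 M | 0.121 M | run made earlier |  |
| theta | 0.11 M | 0.11 M | 0.121 M | one stirred flow tank at steady state, fed with the mixture as stated, mean residence time 6.0 min |  |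
| delta | 0.11 M | 0.11 M | 0.121 M | one stirred flow tank at steady state, fed with the mixture as stated, mean residence time 30.0 min |  |
| gamma | 0.11 M | 0.11 M | 0.121 M (fed, over 4.80 min) | all but Q at the start; Q goes in evenly over 4.80 min, the run ends at 6.0 min | 6.0 min |
| eta | 0.11 M | 0.11 M | 0.121 M | a closed flask charged with all of it at once and left for 6.0 min | 6.0 min |

- north-east (time / min: X / %, J / %): 1.33: 6.6, 43.5; 2.50: 8.9, 40.1; 4.00: 14.1, 37.8; 5.00: 13.7, 36.6; 6.00: 16.9, 33.4
- north (time / min: X / %, J / %): 0.667: 3.0, 46.9; 2.00: 7.5, 40.3; 3.00: 10.6, 38.7; 5.00: 18.8, 32.4; 8.00: 21.8, 28.2
- east (time / min: X / %, J / %): 0.500: 1.9, 47.4; 1.00: 2.6, 45.3; 2.00: 7.4, 42.7; 4.00: 14.6, 35.5; 8.00: 20.7, 29.1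

(each reading ± 1 percentage point)

- the set-up with the highest amount of X at the outlet or at the end, in percent of the J and L together put in ("none" if the first two lie within 2 percentage points) (theta / delta / gamma / eta / none)
- amount of X at the outlet or at the end, in percent of the J and L together put in, theta
- amount of X at the outlet or at the end, in percent of the J and L together put in, delta
- amount of X at the outlet or at the end, in percent of the J and L together put in, gamma
- amount of X at the outlet or at the end, in percent of the J and L together put in, eta

- G is single-handed; J and L are mirror images of each other, charged as a racemate, each of them at the stated concentration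
- the stated concentrations are those of everything mixed, before any reaction; amounts are the same in each set-up
- steps that have been proposed: Q + G + J -> G + X; Q + G + L -> G + E; Q <-> D
- the feed brings no volume worth counting
- the earlier runs were made in a closed, stirred flask

- Integrating d[J]/dt = −k[G][Q][J] in closed form, you find that what J feels is ∫[Q]dt, which is why I reckon gamma from the north-east run, its nearest simulated neighbour with the same charges.
- The north-east run had its Q at the start, but gamma receives it evenly over 4.80 min, so gamma's Q arrives on average at 2.40 min. I therefore read gamma at 6.0 min as a closed flask of the younger age 3.60 min.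
- Between 2.50 min and 4.00 min the north-east run reads J at 40.1% and 37.8%, so at that age J stands near 38.4%.
- Gamma's dose is then 0.264, where the dose means the logarithm of charged [J] over present [J], equal to k[G]∫[Q]dt.
- My reckoning gives gamma X at 11.6%, less than the 16.9% the north-east run reads at 6.00 min, because I take gamma's Q to be younger, 3.60 min against 6.00 min.
- The forecast, holding that “the integrated Q exposure is lower”, puts gamma at 12%, a little above my figure. It puts eta at 16.5%, theta at 12.7% and delta at 22.5%, and it names delta as best.
- The simulation gives theta 12.6%, delta 21.3%, gamma 12.0% and eta 16.5%, so delta is highest, and the forecast's order holds.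

    Q + G + J → G + X (k = 52.5 /M²/s)
    Q + G + L → G + E (k = 24.1 /M²/s)
    Q ⇌ D (K = 1.10, k = 8.34 × 10⁻⁴ /s)

- Take the neighbouring flask, like gamma but with 0.48 M of Q, read at the same 6.0 min. Q enters in the same way, so you scale gamma's dose by the ratio of charges, 3.97, and get 1.05. That reckons J at 17.5% and X at 32.5%. The neighbouring flask holds J at 16.1% and X at 33.9%.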